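The plan rests on cutting the C5–C6 bond of the α-acetoxy ketone in the cyclohexanone ring (C5 ketone carbon, C6 acetoxy-bearing carbon). A carbene-catalysed intramolecular crossed benzoin reaction closes the six-membered ring from an open-chain 1,6-dialdehyde. In one operation it turns the enal carbon into the C5 ketone and the saturated aldehyde carbon into the C6 carbinol, sets C6, and leaves a C3=C4 enone for a later hydroxyl-directed epoxidation. The precursor is a (Z)-enal/aldehyde that already carries C1, C2 and C8. It is built by an Evans syn-aldol between a 4-angeloyloxygeranoyl imide dienolate (from sulcatone) and a (Z)-C5 enal.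

Key step: step 13

Remark: atom labels used throughout are C1 (ring CH bearing the side chain), C2 (ring CH–O next to the epoxide), C3 and C4 (epoxide carbons, C4 bears the methyl), C5 (ketone), C6 (ring CH–O next to the ketone), C7 (side-chain sp2 carbon), C14 (its =CH2), C8 (side-chain CH–O), C9–C11 (prenyl); angeloyl = (2Z)-2-methylbut-2-enoyl.

Step 1
Reactants: 1 6-methylhept-5-en-2-one (sulcatone)
Product: 3 (3S)-3-hydroxy-6-methylhept-5-en-2-one, via anilinooxy ketone 2 (not isolated)
Conditions: D-proline (20 mol%), PhNO (slow addition), excess 1, DMSO, rt; then CuSO4·5H2O (30 mol%), MeOH, 0 °C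
Reagents that add atoms: nitrosobenzene, O=Nc1ccccc1
Why: Proline-catalysed α-aminoxylation (nitroso aldol via the more substituted enamine), in which the carboxylic acid of D-proline guides the oxygen of PhN=O to one enamine face so that C8 should form as S, followed by copper-mediated N–O cleavage to the α-hydroxy ketone.

Step 2
Reactants: 3 (3S)-3-hydroxy-6-methylhept-5-en-2-one; 4 tert-butyl (triphenylphosphoranylidene)acetate
Product: 5 tert-butyl (2E,4S)-4-hydroxy-3,7-dimethylocta-2,6-dienoate
Conditions: toluene, 90 °C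
Reagents that add atoms: none
Why: Wittig olefination with a stabilised ylide, for which α-hydroxy ketones are activated substrates; the E enoate (C8 trans to the ester) should dominate, the minor Z isomer is removed, and the neutral conditions leave C8 untouched.

Step 3
Reactants: 5 tert-butyl (2E,4S)-4-hydroxy-3,7-dimethylocta-2,6-dienoate; 6 angelic acid
Product: 8 tert-butyl (2E,4S)-4-(angeloyloxy)-3,7-dimethylocta-2,6-dienoate, via mixed anhydride 7 (not isolated)
Conditions: 6, 2,4,6-trichlorobenzoyl chloride, Et3N, toluene, rt; then 5, 80 °C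
Reagents that add atoms: none
Why: Yamaguchi esterification through the mixed anhydride without a nucleophilic catalyst, the usual way to make angelates without Z-to-E isomerisation; no stereocentre is touched.

Step 4
Reactants: 8 tert-butyl (2E,4S)-4-(angeloyloxy)-3,7-dimethylocta-2,6-dienoate
Product: 10 (2E,4S)-4-(angeloyloxy)-3,7-dimethylocta-2,6-dienoic acid, via trimethylsilyl ester 9 (not isolated)
Conditions: TMSOTf, 2,6-lutidine, CH2Cl2, 0 °C to rt; aqueous work-up (pH 4 buffer)
Reagents that add atoms: none
Why: Silyl-triflate-mediated cleavage of the tert-butyl ester (loss of 2-methylpropene, silyl ester hydrolysed on work-up) under buffered aprotic conditions that should spare the angelate and the trisubstituted alkene.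

Step 5
Reactants: 10 (2E,4S)-4-(angeloyloxy)-3,7-dimethylocta-2,6-dienoic acid; 11 (4R)-4-benzyl-1,3-oxazolidin-2-one
Product: 13 (4R)-4-benzyl-3-[(2E,4S)-4-(angeloyloxy)-3,7-dimethylocta-2,6-dienoyl]-1,3-oxazolidin-2-one, via pivalic mixed anhydride 12 (not isolated)
Conditions: PivCl, Et3N, THF, −20 °C; then 11, LiCl, rt
Reagents that add atoms: none
Why: N-acylation of the oxazolidinone through the mixed pivalic anhydride with LiCl and Et3N, mild conditions that avoid a lithiated oxazolidinone and should keep the angelate intact.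

Step 6
Reactants: 14 prop-2-yn-1-ol
Product: 16 (2Z)-3-iodo-2-methylprop-2-en-1-ol, via alkenylmagnesium alkoxide 15 (not isolated)
Conditions: MeMgBr (2.2 equiv), CuI (10 mol%), THF, −10 °C to rt; then I2, −78 to 0 °C
Reagents that add atoms: methylmagnesium bromide, C[Mg]Br; iodine, II
Why: Copper-catalysed anti-carbomagnesiation of the propargylic alkoxide places the methyl on C4 and magnesium cis to the CH2O group in a chelate, and iodination with retention fixes the Z geometry that the ring closure later needs.

Step 7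
Reactants: 16 (2Z)-3-iodo-2-methylprop-2-en-1-ol
Product: 17 triethyl{[(2Z)-3-iodo-2-methylprop-2-en-1-yl]oxy}silane
Conditions: TESCl, imidazole, CH2Cl2, 0 °C
Reagents that add atoms: chlorotriethylsilane, CC[Si](Cl)(CC)CC
Why: Standard silylation of the primary allylic alcohol as a silyl ether that can later be removed in the presence of a secondary tert-butyldimethylsilyl ether.

Step 8
Reactants: 17 triethyl{[(2Z)-3-iodo-2-methylprop-2-en-1-yl]oxy}silane
Product: 19 (2Z)-3-methyl-4-(triethylsilyloxy)but-2-enal, via alkenyllithium 18 (not isolated)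
Conditions: t-BuLi (2 equiv), Et2O, −78 °C; DMF; aq. NH4Cl
Reagents that add atoms: N,N-dimethylformamide, CN(C)C=O
Why: Iodine–lithium exchange with retention of alkene geometry followed by formylation with DMF, run in ether at low temperature to suppress 1,4 oxygen-to-carbon silyl migration.

Step 9
Reactants: 13 (4R)-4-benzyl-3-[(2E,4S)-4-(angeloyloxy)-3,7-dimethylocta-2,6-dienoyl]-1,3-oxazolidin-2-one; 19 (2Z)-3-methyl-4-(triethylsilyloxy)but-2-enal
Product: 22 (4R)-4-benzyl-3-{(2R,3S,4Z)-3-hydroxy-5-methyl-2-[(3S)-3-(angeloyloxy)-6-methylhepta-1,5-dien-2-yl]-6-(triethylsilyloxy)hex-4-enoyl}-1,3-oxazolidin-2-one, via boron dienolate 20 (not isolated), via boron aldolate 21 (not isolated)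
Conditions: Bu2BOTf, Et3N, CH2Cl2, −78 to 0 °C; 19, −78 to −20 °C; pH 7 buffer, MeOH, H2O2, 0 °C
Reagents that add atoms: none
Why: Evans syn-aldol of the dibutylboron dienolate (vinylogous soft enolisation at the C14 methyl, which lies cis to the carbonyl), which reacts at the α-carbon C1 through a closed Zimmerman–Traxler chair on the face away from the benzyl group, setting C1 and C2 syn and creating the C7=C14 methylene.

Step 10
Reactants: 22 aldol adduct (C2–OH)
Product: 23 (4R)-4-benzyl-3-{(2R,3S,4Z)-3-(tert-butyldimethylsilyloxy)-5-methyl-2-[(3S)-3-(angeloyloxy)-6-methylhepta-1,5-dien-2-yl]-6-(triethylsilyloxy)hex-4-enoyl}-1,3-oxazolidin-2-one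
Conditions: TBSOTf, 2,6-lutidine, CH2Cl2, −78 °C
Reagents that add atoms: tert-butyldimethylsilyl triflate, CC(C)(C)[Si](C)(C)OS(=O)(=O)C(F)(F)F
Why: Silyl ether formation at the secondary allylic C2 hydroxyl, giving a poor leaving group that blocks lactol formation and redox side paths in the carbene step.

Step 11
Reactants: 23 silylated imide
Product: 25 (2S,3S,4Z)-3-(tert-butyldimethylsilyloxy)-5-methyl-2-[(3S)-3-(angeloyloxy)-6-methylhepta-1,5-dien-2-yl]hex-4-ene-1,6-diol, via C6 alcohol 24 (not isolated)
Conditions: LiBH4, MeOH (1 equiv), THF, 0 °C; aqueous work-up; then PPTS, MeOH, 0 °C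
Reagents that add atoms: none
Why: Hydride reduction of the activated imide carbonyl releases the auxiliary and gives the C6 primary alcohol much faster than the hindered conjugated angelate reacts, and mild acid methanolysis then removes the primary triethylsilyl ether far faster than the secondary tert-butyldimethylsilyl ether.

Step 12
Reactants: 25 (Z)-ene-1,6-diol
Product: 26 (2R,3S,4Z)-3-(tert-butyldimethylsilyloxy)-5-methyl-2-[(3S)-3-(angeloyloxy)-6-methylhepta-1,5-dien-2-yl]hex-4-enedial
Conditions: Dess–Martin periodinane, pyridine, CH2Cl2, 0 °C to rt; filtered through silica and used at once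
Reagents that add atoms: none
Why: Dess–Martin oxidation of both primary alcohols under buffered, non-epimerising conditions, which should keep the Z enal geometry and the C1 centre next to the new aldehyde.

Step 13
Reactants: 26 (Z)-enal/aldehyde (1,6-dialdehyde)
Product: 27 α'-hydroxy enone: ring C5(=O)–C4(Me)=C3H–C2H(OTBS)–C1H(side chain)–C6H(OH), with the C2 and C6 oxygens on one face and the C1 side chain on the other, 8S
Conditions: 2-(pentafluorophenyl)-6,7-dihydro-5H-pyrrolo[2,1-c][1,2,4]triazol-2-ium tetrafluoroborate (20 mol%), i-Pr2NEt (20 mol%), CH2Cl2 (0.02 M), rt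
Reagents that add atoms: none
Why: The triazolylidene adds to the C5 formyl group of the enal and proton transfer gives the conjugated Breslow intermediate, an acyl anion equivalent at C5, which attacks the C6 aldehyde and then releases the carbene to leave the C5 ketone and the C6 carbinol (benzoin mechanism). The closest known reaction type is the carbene-catalysed intramolecular crossed benzoin cyclisation of 1,6-dialdehydes to 2-hydroxycyclohexanones. The cyclohexenone ring closes in a 6-exo-trig mode, C5 attacking the C6 carbonyl while the Z C3=C4 bond holds the two chain ends together. The new C6 centre is controlled by the existing C1 and C2 centres: a chair-like transition state with the C1 side chain and the C2 silyl ether equatorial should place the C6 hydroxyl equatorial, trans to the side chain, and the reversible benzoin step and α-ketol enolisation lead to the same all-equatorial isomer. The step needs the enal carbon, not C6, to end as the ketone and needs the acyl anion pathway instead of homoenolate or redox chemistry; the regioisomeric acyloin lacks enone conjugation and should drain back through retro-benzoin, the β-carbon C3 could reach C6 only through a four-membered ring, and the electron-poor N-pentafluorophenyl catalyst with a catalytic amine in an aprotic solvent disfavours β-protonation. The weak base should also limit epimerisation at C1 and loss of the β-silyloxy group before ring closure.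

Step 14
Reactants: 27 α'-hydroxy enone (C2–OTBS, C6–OH)
Product: 29 diacetate enone (C2–OAc and C6–OAc cis to each other, trans to the C1 side chain), via enone diol 28 (not isolated)
Conditions: HF·pyridine, pyridine, THF, 0 °C to rt; work-up; then Ac2O, pyridine, DMAP (cat.), CH2Cl2, 0 °C
Reagents that add atoms: acetic anhydride, CC(=O)OC(C)=O
Why: Buffered fluoride desilylation followed by acetylation of both secondary alcohols installs the two final acetates; C6, which could enolise, already has the more stable equatorial configuration.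

Step 15
Reactants: 29 diacetate enone
Product: 30 allylic alcohol (C5–OH trans to the C6 acetate, on the face of the C1 side chain)
Conditions: NaBH4, CeCl3·7H2O, MeOH, −78 °C; AcOH quench
Reagents that add atoms: none
Why: Luche 1,2-reduction in which hydride should add axially to C5 of the half-chair that holds the C1, C2 and C6 substituents pseudo-equatorial (as in carvone to cis-carveol), giving the equatorial C5 alcohol trans to the C6 acetate.

Step 16
Reactants: 30 allylic alcohol
Product: 31 epoxy alcohol (epoxide oxygen on C3/C4 cis to the C5 hydroxyl, trans to the C2 acetate)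
Conditions: VO(acac)2 (5 mol%), t-BuOOH (in decane), CH2Cl2, 0 °C to rt
Reagents that add atoms: tert-butyl hydroperoxide, CC(C)(C)OO
Why: Vanadium-catalysed hydroxyl-directed epoxidation, in which the allylic C5 hydroxyl delivers the peroxide oxygen to its own face of the C3=C4 bond (also the face away from the C2 acetate) and so sets C3 and C4, while the undirected alkenes and the angelate should not react.

Step 17
Reactants: 31 epoxy alcohol
Product: 32 target, (1R,2R,3S,4S,6S,8S) in the labels above
Conditions: Dess–Martin periodinane, pyridine, CH2Cl2, 0 °C to rt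
Reagents that add atoms: none
Why: Dess–Martin oxidation of the C5 alcohol to the ketone under buffered conditions completes the α,β-epoxy ketone without touching any stereocentre.

Compound list
1 | 6-methylhept-5-en-2-one (sulcatone) | CC(=O)CCC=C(C)C | starting material
2 | (3S)-6-methyl-3-(phenylaminooxy)hept-5-en-2-one | CC(=O)[C@H](CC=C(C)C)ONc1ccccc1 | intermediate
3 | (3S)-3-hydroxy-6-methylhept-5-en-2-one | CC(=O)[C@H](CC=C(C)C)O | intermediate
4 | tert-butyl (triphenylphosphoranylidene)acetate | CC(C)(C)OC(=O)C=P(c1ccccc1)(c1ccccc1)c1ccccc1 | starting material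
5 | tert-butyl (2E,4S)-4-hydroxy-3,7-dimethylocta-2,6-dienoate | C/C(=C\C(=O)OC(C)(C)C)[C@H](CC=C(C)C)O | intermediate
6 | angelic acid, (2Z)-2-methylbut-2-enoic acid | C/C=C(/C)C(=O)O | starting material
7 | angelic 2,4,6-trichlorobenzoic anhydride | C/C=C(/C)C(=O)OC(=O)c1c(Cl)cc(Cl)cc1Cl | intermediate
8 | tert-butyl (2E,4S)-4-(angeloyloxy)-3,7-dimethylocta-2,6-dienoate | C/C(=C\C(=O)OC(C)(C)C)[C@H](CC=C(C)C)OC(=O)/C(C)=C\C | intermediate
9 | trimethylsilyl (2E,4S)-4-(angeloyloxy)-3,7-dimethylocta-2,6-dienoate | C/C(=C\C(=O)O[Si](C)(C)C)[C@H](CC=C(C)C)OC(=O)/C(C)=C\C | intermediate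
10 | (2E,4S)-4-(angeloyloxy)-3,7-dimethylocta-2,6-dienoic acid | C/C(=C\C(=O)O)[C@H](CC=C(C)C)OC(=O)/C(C)=C\C | intermediate
11 | (4R)-4-benzyl-1,3-oxazolidin-2-one | O=C1N[C@H](Cc2ccccc2)CO1 | starting material
12 | pivalic mixed anhydride of acid 10 | C/C(=C\C(=O)OC(=O)C(C)(C)C)[C@H](CC=C(C)C)OC(=O)/C(C)=C\C | intermediate
13 | (4R)-4-benzyl-3-[(2E,4S)-4-(angeloyloxy)-3,7-dimethylocta-2,6-dienoyl]-1,3-oxazolidin-2-one | C/C(=C\C(=O)N1[C@H](Cc2ccccc2)COC1=O)[C@H](CC=C(C)C)OC(=O)/C(C)=C\C | intermediate
14 | prop-2-yn-1-ol | C#CCO | starting material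
15 | bromomagnesium (2Z)-3-(bromomagnesio)-2-methylprop-2-en-1-olate | Br[Mg]OC/C(C)=C\[Mg]Br | intermediate
16 | (2Z)-3-iodo-2-methylprop-2-en-1-ol | OC/C(C)=C\I | intermediate
17 | triethyl{[(2Z)-3-iodo-2-methylprop-2-en-1-yl]oxy}silane | CC[Si](CC)(CC)OC/C(C)=C\I | intermediate
18 | (1Z)-2-methyl-3-(triethylsilyloxy)prop-1-enyllithium | CC[Si](CC)(CC)OC/C(C)=C\[Li] | intermediate
19 | (2Z)-3-methyl-4-(triethylsilyloxy)but-2-enal | CC[Si](CC)(CC)OC/C(C)=C\C=O | intermediate
20 | Z(O) dibutylboron dienolate of imide 13 (C7=C14 and C1=C6 double bonds) | C=C(/C=C(\OB(CCCC)CCCC)N1[C@H](Cc2ccccc2)COC1=O)[C@H](CC=C(C)C)OC(=O)/C(C)=C\C | intermediate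
21 | dibutylboron aldolate of 22 | C=C([C@@H](C(=O)N1[C@H](Cc2ccccc2)COC1=O)[C@@H](OB(CCCC)CCCC)/C=C(C)\CO[Si](CC)(CC)CC)[C@H](CC=C(C)C)OC(=O)/C(C)=C\C | intermediate
22 | (4R)-4-benzyl-3-{(2R,3S,4Z)-3-hydroxy-5-methyl-2-[(3S)-3-(angeloyloxy)-6-methylhepta-1,5-dien-2-yl]-6-(triethylsilyloxy)hex-4-enoyl}-1,3-oxazolidin-2-one | C=C([C@@H](C(=O)N1[C@H](Cc2ccccc2)COC1=O)[C@@H](O)/C=C(C)\CO[Si](CC)(CC)CC)[C@H](CC=C(C)C)OC(=O)/C(C)=C\C | intermediate
23 | (4R)-4-benzyl-3-{(2R,3S,4Z)-3-(tert-butyldimethylsilyloxy)-5-methyl-2-[(3S)-3-(angeloyloxy)-6-methylhepta-1,5-dien-2-yl]-6-(triethylsilyloxy)hex-4-enoyl}-1,3-oxazolidin-2-one | C=C([C@@H](C(=O)N1[C@H](Cc2ccccc2)COC1=O)[C@@H](O[Si](C)(C)C(C)(C)C)/C=C(C)\CO[Si](CC)(CC)CC)[C@H](CC=C(C)C)OC(=O)/C(C)=C\C | intermediate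
24 | (2S,3S,4Z)-3-(tert-butyldimethylsilyloxy)-5-methyl-2-[(3S)-3-(angeloyloxy)-6-methylhepta-1,5-dien-2-yl]-6-(triethylsilyloxy)hex-4-en-1-ol | C=C([C@@H](CO)[C@@H](O[Si](C)(C)C(C)(C)C)/C=C(C)\CO[Si](CC)(CC)CC)[C@H](CC=C(C)C)OC(=O)/C(C)=C\C | intermediate
25 | (2S,3S,4Z)-3-(tert-butyldimethylsilyloxy)-5-methyl-2-[(3S)-3-(angeloyloxy)-6-methylhepta-1,5-dien-2-yl]hex-4-ene-1,6-diol | C=C([C@@H](CO)[C@@H](O[Si](C)(C)C(C)(C)C)/C=C(C)\CO)[C@H](CC=C(C)C)OC(=O)/C(C)=C\C | intermediate
26 | (2R,3S,4Z)-3-(tert-butyldimethylsilyloxy)-5-methyl-2-[(3S)-3-(angeloyloxy)-6-methylhepta-1,5-dien-2-yl]hex-4-enedial | C=C([C@@H](C=O)[C@@H](O[Si](C)(C)C(C)(C)C)/C=C(C)\C=O)[C@H](CC=C(C)C)OC(=O)/C(C)=C\C | intermediate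
27 | α'-hydroxy enone: 6-hydroxy-2-methylcyclohex-2-enone with C2–OTBS and C6–OH cis to each other and trans to the C1 side chain, 8S angelate | C=C([C@@H]1[C@@H](O[Si](C)(C)C(C)(C)C)C=C(C)C(=O)[C@H]1O)[C@H](CC=C(C)C)OC(=O)/C(C)=C\C | intermediate
28 | enone diol (C2–OH, C6–OH; same configuration as 27) | C=C([C@@H]1[C@@H](O)C=C(C)C(=O)[C@H]1O)[C@H](CC=C(C)C)OC(=O)/C(C)=C\C | intermediate
29 | diacetate enone (C2–OAc, C6–OAc; same configuration as 27) | C=C([C@@H]1[C@@H](OC(C)=O)C=C(C)C(=O)[C@H]1OC(C)=O)[C@H](CC=C(C)C)OC(=O)/C(C)=C\C | intermediate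
30 | allylic alcohol (C5–OH trans to C6–OAc, cis to the C1 side chain) | C=C([C@@H]1[C@@H](OC(C)=O)C=C(C)[C@H](O)[C@H]1OC(C)=O)[C@H](CC=C(C)C)OC(=O)/C(C)=C\C | intermediate
31 | epoxy alcohol (C3/C4 epoxide oxygen cis to C5–OH, trans to C2–OAc) | C=C([C@@H]1[C@@H](OC(C)=O)[C@@H]2O[C@]2(C)[C@H](O)[C@H]1OC(C)=O)[C@H](CC=C(C)C)OC(=O)/C(C)=C\C | intermediate
32 | target: epoxy ketone with C2 and C6 acetates and the C8 angelate, (1R,2R,3S,4S,6S,8S) in route labels | C=C([C@@H]1[C@@H](OC(C)=O)[C@@H]2O[C@]2(C)C(=O)[C@H]1OC(C)=O)[C@H](CC=C(C)C)OC(=O)/C(C)=C\C | target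

Total step count: 17. Longest linear sequence: 14 steps (steps 1–5 and 9–17); steps 6–8 form the side branch to enal 19.

Steps most likely to fail

Step 13 (key step). The extended Breslow intermediate may be protonated at C3 and drift into redox or homoenolate chemistry, the enal may isomerise from Z to E before it can close, or the base may epimerise C1 or eliminate the C2 silyloxy group. The fallback sets out from dialdehyde 26 and avoids base and carbene. A reductive pinacol cyclisation with SmI2 (t-BuOH, THF, −78 °C) should give the cyclohexene diol F1, and MnO2 in CH2Cl2 should then oxidise only the allylic C5 hydroxyl. This rejoins the route at 27; a C6 epimer, if formed, can equilibrate through the α-ketol with a trace of amine base.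

Step 15. Hydride may be delivered to the other face of C5, or the C6 acetyl group may migrate to the new C5 hydroxyl; either would misdirect the epoxidation of step 16. The fallback sets out from 27 and replaces reduction, directed epoxidation and re-oxidation by a nucleophilic (Weitz–Scheffer) epoxidation of the enone with t-BuOOH and DBU in CH2Cl2. It keeps the bulky C2 silyl ether to screen its face and should give the epoxy ketone silyl ether F2. HF·pyridine then gives the epoxy diol F3, and Ac2O/pyridine rejoins the route at target 32.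

Step 9. The vinylogous soft enolisation may be sluggish or may compete with deprotonation at C8, and long exposure may erode the Z geometry of enal 19. The fallback sets out from 13 and moves the γ-deprotonation into a separate step. NaN(SiMe3)2 in THF at −78 °C followed by kinetic α-protonation with AcOH should give the deconjugated imide F4. Ordinary α-enolisation of F4 with Bu2BOTf and i-Pr2NEt and addition of 19 rejoin the route at 22.

Further compounds
F1 | step 13 | cyclohexene cis-diol (C5–OH and C6–OH cis, C2–OTBS, configuration at C1, C2, C6 and C8 as in 27) | C=C([C@@H]1[C@@H](O[Si](C)(C)C(C)(C)C)C=C(C)[C@@H](O)[C@H]1O)[C@H](CC=C(C)C)OC(=O)/C(C)=C\C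
F2 | step 15 | epoxy ketone silyl ether (C2–OTBS, C6–OH, epoxide trans to C2–O) | C=C([C@@H]1[C@@H](O[Si](C)(C)C(C)(C)C)[C@@H]2O[C@]2(C)C(=O)[C@H]1O)[C@H](CC=C(C)C)OC(=O)/C(C)=C\C
F3 | step 15 | epoxy ketone diol (C2–OH, C6–OH) | C=C([C@@H]1[C@@H](O)[C@@H]2O[C@]2(C)C(=O)[C@H]1O)[C@H](CC=C(C)C)OC(=O)/C(C)=C\C
F4 | step 9 | (4R)-4-benzyl-3-[(4S)-4-(angeloyloxy)-7-methyl-3-methylideneoct-6-enoyl]-1,3-oxazolidin-2-one | C=C(CC(=O)N1[C@H](Cc2ccccc2)COC1=O)[C@H](CC=C(C)C)OC(=O)/C(C)=C\C
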